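**Retrosynthetic overview**

1. The target is reached by Saegusa oxidation of a C7 enol silane; before that, the C8 carbinol is set by hydride reduction of a C8 ketone on the face away from the angular methyl, and the 4-methoxybenzoate is placed on the C4 hydroxyl of a trans-fused hydroazulene diol.
2. That diol comes from the cycloadduct by Rubottom oxidation at C8, methylation at C6 and hydroboration of the C3a=C4 alkene (C3a–H and C4–OH added syn, trans ring fusion).
3. The cycloadduct comes from an acyclic enyne by a rhodium-catalysed [5+2] cycloaddition that forms C8a–C3a and C4–C5 and closes the five- and seven-membered rings in the same step; no other step forms a ring of the skeleton.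
4. The enyne comes from an alkenyl iodide and a cyclopropanone hemiketal; the iodide comes from D-valine by dioxolanone allylation (C3 centre), two alkyne homologations and carboalumination–iodination.
5. Feature: the C7 ketone/C8 carbinol pair of the seven-membered ring is the enol silane left by a 1-siloxy-1-alkenylcyclopropane, and the five-membered ring is the three-atom tether C1–C2–C3 through the isopropyl carbinol carbon, linking the alkene carbon (C8a) to the alkyne carbon (C3a).

Key step: step 16

Remark: azulene numbering is used (C1, C2 ring CH2; C3 isopropyl carbinol; C3a ring-fusion CH; C4 ester carbon; C5, C6; C7 ketone; C8 carbinol; C8a methyl-bearing carbon); the C6, C7 and C8 centres that step 22 erases are assumed to be carried as mixtures and are written without descriptor.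

**Route**

Step 1
Reactants: 1 D-valine
Product: 2 (R)-2-hydroxy-3-methylbutanoic acid
Conditions: NaNO2, 1 M H2SO4 (aq), 0 °C → rt
Reagents that add atoms: water, O
Why: Diazotisation of the α-amino acid with hydrolysis through the α-lactone (double inversion) should replace nitrogen by hydroxyl with net retention, so C2 stays R.

Step 2
Reactants: 2 (R)-2-hydroxy-3-methylbutanoic acid; 3 pivalaldehyde
Product: 4 (2R,5R)-2-tert-butyl-5-(propan-2-yl)-1,3-dioxolan-4-one
Conditions: TsOH·H2O (cat.), H2SO4 (cat.), pentane, reflux, Dean–Stark; cis isomer by crystallisation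
Reagents that add atoms: none
Why: Acid-catalysed acetalisation under equilibrating conditions favours the cis-2,5-disubstituted dioxolanone, so the existing C5 centre sets the new acetal centre (self-regeneration of stereocentres).

Step 3
Reactants: 4 cis-dioxolanone; 5 allyl bromide
Product: 7 (2R,5R)-2-tert-butyl-5-(prop-2-en-1-yl)-5-(propan-2-yl)-1,3-dioxolan-4-one, via lithium enolate 6 (not isolated)
Conditions: LiN(iPr)2, THF, −78 °C; then 5, −78 → −30 °C
Reagents that add atoms: none
Why: Enolate alkylation in which the tert-butyl group shields one face of the planar enolate, so the allyl group enters trans to it and takes the place of the former C5 hydrogen, rebuilding C5 as a quaternary centre.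

Step 4
Reactants: 7 allyl dioxolanone
Product: 8 (2R)-2-(propan-2-yl)pent-4-ene-1,2-diol
Conditions: LiAlH4, THF, 0 °C → rt; Fieser work-up
Reagents that add atoms: none
Why: Hydride reduction of the acylal-type lactone takes the carboxyl carbon to CH2OH and releases the tertiary alcohol without touching the quaternary centre.

Step 5
Reactants: 8 diol
Product: 9 (2R)-2-hydroxy-2-(propan-2-yl)pent-4-enal
Conditions: SO3·pyridine, DMSO, iPr2NEt, CH2Cl2, 0 °C; used crude
Reagents that add atoms: none
Why: Parikh–Doering oxidation takes only the primary alcohol to the aldehyde, the tertiary alcohol cannot be oxidised and the quaternary α-carbon cannot epimerise.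

Step 6
Reactants: 9 hydroxy aldehyde
Product: 10 (3R)-3-(propan-2-yl)hex-5-en-1-yn-3-ol
Conditions: dimethyl (1-diazo-2-oxopropyl)phosphonate, K2CO3, MeOH, 0 °C → rt
Reagents that add atoms: dimethyl (1-diazo-2-oxopropyl)phosphonate, CC(=O)C(=[N+]=[N-])P(=O)(OC)OC
Why: Ohira–Bestmann homologation (Seyferth–Gilbert type) converts the aldehyde into the terminal alkyne under mild carbonate conditions that tolerate the free tertiary alcohol.

Step 7
Reactants: 10 propargylic alcohol
Product: 12 (3R)-3-(propan-2-yl)-1-(triethylsilyl)-3-[(triethylsilyl)oxy]hex-5-en-1-yne, via dilithium alkoxide acetylide 11 (not isolated)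
Conditions: nBuLi (2.2 equiv), Et2O, −78 °C; then Et3SiOTf (2.3 equiv), −78 → 0 °C
Reagents that add atoms: triethylsilyl trifluoromethanesulfonate, CC[Si](CC)(CC)OS(=O)(=O)C(F)(F)F
Why: Double deprotonation and O,C-bis-silylation with the silyl triflate protects the hindered tertiary alcohol and masks the acidic alkyne C–H for the later borane, alane and organolithium steps.

Step 8
Reactants: 12 bis-silyl enyne
Product: 14 (4R)-4-(propan-2-yl)-6-(triethylsilyl)-4-[(triethylsilyl)oxy]hex-5-yn-1-ol, via B-alkyl-9-BBN adduct 13 (not isolated)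
Conditions: 9-BBN, THF, 0 °C → rt; then 30% H2O2, 3 M NaOAc (aq), 0 °C → rt
Reagents that add atoms: hydrogen peroxide, OO
Why: Anti-Markovnikov hydroboration–oxidation, in which 9-BBN should add to the terminal alkene much faster than to the hindered silyl alkyne and the buffered oxidation spares both silyl groups.

Step 9
Reactants: 14 primary alcohol
Product: 15 (4R)-4-(propan-2-yl)-6-(triethylsilyl)-4-[(triethylsilyl)oxy]hex-5-ynal
Conditions: Dess–Martin periodinane, CH2Cl2, 0 °C → rt
Reagents that add atoms: none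
Why: Dess–Martin oxidation of the primary alcohol stops at the aldehyde under near-neutral conditions.

Step 10
Reactants: 15 aldehyde
Product: 16 (3R)-3-(propan-2-yl)-1-(triethylsilyl)-3-[(triethylsilyl)oxy]hepta-1,6-diyne
Conditions: Me3SiCHN2, nBuLi, THF, −78 °C; then 15, −78 → 0 °C
Reagents that add atoms: (trimethylsilyl)diazomethane, C[Si](C)(C)C=[N+]=[N-]
Why: Colvin homologation (addition of the lithiated diazo reagent, Peterson-type loss of silanolate and 1,2-shift in the alkylidene carbene) gives the terminal alkyne without the methanolic carbonate that would cleave the alkynylsilane.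

Step 11
Reactants: 16 diyne
Product: 18 (3R,6E)-7-iodo-6-methyl-3-(propan-2-yl)-1-(triethylsilyl)-3-[(triethylsilyl)oxy]hept-6-en-1-yne, via alkenyl dimethylalane 17 (not isolated)
Conditions: Me3Al, Cp2ZrCl2 (25 mol%), CH2Cl2, 0 °C → rt; then I2, THF, −30 → 0 °C
Reagents that add atoms: trimethylaluminium, C[Al](C)C; iodine, [I][I]
Why: Zirconium-catalysed Negishi carboalumination adds methyl and aluminium syn across the unhindered terminal alkyne (methyl to the internal carbon) and iodinolysis with retention fixes the E alkenyl iodide, while the bulky silyl alkyne should stay inert.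

Step 12
Reactants: 19 (1-ethoxycyclopropoxy)trimethylsilane
Product: 20 1-ethoxycyclopropan-1-ol
Conditions: MeOH, rt; concentrate
Reagents that add atoms: none
Why: Methanolysis of the labile mixed silyl ketal gives the cyclopropanone ethyl hemiketal, a storable cyclopropanone equivalent.

Step 13
Reactants: 18 alkenyl iodide; 20 1-ethoxycyclopropan-1-ol
Product: 24 1-[(1E,5R)-2-methyl-5-(propan-2-yl)-7-(triethylsilyl)-5-[(triethylsilyl)oxy]hept-1-en-6-yn-1-yl]cyclopropan-1-ol, via magnesium hemiketal salt 21 (not isolated), via cyclopropanone 22 (not isolated), via alkenyllithium 23 (not isolated)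
Conditions: 20 (3 equiv), EtMgBr (3 equiv), THF, −78 → 0 °C; separately 18, tBuLi (2.1 equiv), Et2O, −78 °C; combine, −78 °C → rt
Reagents that add atoms: none
Why: Iodine–lithium exchange with retention of alkene geometry and 1,2-addition of the alkenyllithium to cyclopropanone, released in the flask from the bromomagnesium hemiketal salt, should give the tertiary cyclopropanol (organometallic addition to a cyclopropanone equivalent).

Step 14
Reactants: 24 alkenylcyclopropanol
Product: 25 tert-butyldimethylsilyl ether of 24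
Conditions: tBuMe2SiOTf, Et3N, CH2Cl2, −78 → 0 °C
Reagents that add atoms: tert-butyldimethylsilyl trifluoromethanesulfonate, CC(C)(C)[Si](C)(C)OS(=O)(=O)C(F)(F)F
Why: Amine-buffered silylation of the tertiary cyclopropanol avoids acid-promoted ring expansion and gives the 1-siloxy-1-alkenylcyclopropane.

Step 15
Reactants: 25 silyl-protected enyne
Product: 26 tert-butyl(dimethyl)({1-[(1E,5R)-2-methyl-5-(propan-2-yl)-5-[(triethylsilyl)oxy]hept-1-en-6-yn-1-yl]cyclopropyl}oxy)silane
Conditions: K2CO3, MeOH–THF, rt
Reagents that add atoms: none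
Why: Methoxide-mediated protodesilylation should cleave only the C(sp)–Si bond, because the hindered tertiary triethylsilyl ether and the cyclopropyl silyl ether are stable to carbonate in methanol.

Step 16
Reactants: 26 enyne
Product: 27 (3R,8aR)-7-[(tert-butyldimethylsilyl)oxy]-8a-methyl-3-(propan-2-yl)-3-[(triethylsilyl)oxy]-1,2,3,5,6,8a-hexahydroazulene
Conditions: [Rh(CO)2Cl]2 (5 mol%), ClCH2CH2Cl (0.02 M), 80 °C
Reagents that add atoms: none
Why: Monovalent rhodium binds the alkene and opens the strained, siloxy-activated cyclopropane to a σ-alkyl/π-allyl rhodacycle, the tethered alkyne inserts at the methyl-bearing allyl terminus, and C(sp3)–C(sp2) reductive elimination joins the former cyclopropane CH2 to the alkyne CH (the sequence may equally begin with ene–yne oxidative coupling). The closest known reaction type is the rhodium-catalysed intramolecular [5+2] cycloaddition of 1-siloxy- or 1-alkoxy-vinylcyclopropanes with tethered alkynes. The five-membered ring closes by exo insertion of the alkyne through the three-atom tether (C8a–C3a bond) and the seven-membered ring closes by reductive elimination from the ring-expanded rhodacycle (C4–C5 bond). The new quaternary centre C8a is controlled by C3: in the envelope of the forming five-membered ring the isopropyl group should take the pseudo-equatorial site and the silyloxy group the pseudo-axial one, and the rhodium-bearing allyl arm should meet the alkyne on the face away from that silyloxy group, so the methyl group ends cis to OSiEt3. The step needs this facial selectivity and cycloaddition in preference to alkyne oligomerisation; the fully substituted propargylic carbon (Thorpe–Ingold effect), the E alkene that keeps the tether away from the cyclopropane in the reactive s-cis conformer, the siloxy group that speeds ring opening, and high dilution are meant to secure them.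

Step 17
Reactants: 27 cycloadduct
Product: 29 (3R,8aS)-8-[(tert-butyldimethylsilyl)oxy]-8a-methyl-3-(propan-2-yl)-3-[(triethylsilyl)oxy]-2,3,5,6,8,8a-hexahydroazulen-7(1H)-one, via silyloxy epoxide 28 (not isolated)
Conditions: mCPBA (1.05 equiv), NaHCO3, CH2Cl2, −20 → 0 °C
Reagents that add atoms: 3-chloroperoxybenzoic acid, OOC(=O)c1cccc(Cl)c1
Why: Rubottom oxidation, in which the electron-rich enol silane should be epoxidised much faster than the hindered ring-fusion alkene and the silyloxy epoxide opens with 1,4-silyl shift to the C8 silyloxy ketone; the C8 configuration formed here is erased in step 22, so either epimer serves.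

Step 18
Reactants: 29 silyloxy ketone
Product: 31 (3R,8aS)-8-[(tert-butyldimethylsilyl)oxy]-6,8a-dimethyl-3-(propan-2-yl)-3-[(triethylsilyl)oxy]-2,3,5,6,8,8a-hexahydroazulen-7(1H)-one, via lithium enolate 30 (not isolated)
Conditions: LiN(iPr)2, THF, −78 °C; then MeI, −78 → −40 °C
Reagents that add atoms: iodomethane, CI
Why: Kinetic enolate alkylation, in which the amide base should remove the unhindered C6 proton and not the neopentyl, silyloxy-bearing C8–H, so methyl enters at C6 (its configuration is erased later).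

Step 19
Reactants: 31 methyl ketone
Product: 33 (3R,3aS,4S,8aS)-8-[(tert-butyldimethylsilyl)oxy]-6,8a-dimethyl-3-(propan-2-yl)-3-[(triethylsilyl)oxy]decahydroazulene-4,7-diol, via organoborane 32 (not isolated)
Conditions: BH3·THF (4 equiv), THF, 0 °C → rt; then 30% H2O2, 3 M NaOAc (aq), 0 °C → rt
Reagents that add atoms: hydrogen peroxide, OO
Why: Hydroboration–oxidation, in which boron adds to the less substituted C4 and hydrogen to C3a syn on the face away from the angular methyl and the C3 silyloxy group (the course known for steroidal 5-enes), setting the trans ring fusion and the C4 alcohol together, while the C7 ketone is reduced in the same pot to an alcohol that step 22 re-oxidises.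

Step 20
Reactants: 33 diol; 34 4-methoxybenzoyl chloride
Product: 35 (3R,3aS,4S,8aS)-8-[(tert-butyldimethylsilyl)oxy]-7-hydroxy-6,8a-dimethyl-3-(propan-2-yl)-3-[(triethylsilyl)oxy]decahydroazulen-4-yl 4-methoxybenzoate
Conditions: 34 (1.2 equiv), pyridine, DMAP (cat.), CH2Cl2, 0 °C → rt
Reagents that add atoms: none
Why: Nucleophile-catalysed acylation should occur at the C4 hydroxyl, because the C7 hydroxyl is flanked by the methyl-bearing C6 and the silyloxy-bearing neopentyl C8 (site-selective esterification by steric differentiation).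

Step 21
Reactants: 35 monoester
Product: 36 (3R,3aS,4S,8aS)-3,7,8-trihydroxy-6,8a-dimethyl-3-(propan-2-yl)decahydroazulen-4-yl 4-methoxybenzoate
Conditions: HF·pyridine, pyridine, THF, 0 °C → rt
Reagents that add atoms: none
Why: Fluoride-mediated desilylation should remove both silyl ethers and leave the aryl ester, exposing the C7/C8 diol and the tertiary C3 alcohol.

Step 22
Reactants: 36 triol ester
Product: 38 (3R,3aS,4S,8aS)-3,7-dihydroxy-6,8a-dimethyl-8-oxo-3-(propan-2-yl)-1,2,3,3a,4,5,8,8a-octahydroazulen-4-yl 4-methoxybenzoate, via 1,2-diketone 37 (not isolated)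
Conditions: (COCl)2, DMSO, CH2Cl2, −78 °C; then Et3N, −78 → 0 °C
Reagents that add atoms: none
Why: Swern oxidation should convert the vicinal diol into the 1,2-diketone without C–C cleavage, and because C8 has no enolisable neighbour the diketone can enolise only towards C6, giving the diosphenol with the carbonyl at C8 and erasing the C6, C7 and C8 configurations.

Step 23
Reactants: 38 diosphenol
Product: 39 (3R,3aS,4S,8aS)-3-hydroxy-6,8a-dimethyl-8-oxo-3-(propan-2-yl)-7-[(triethylsilyl)oxy]-1,2,3,3a,4,5,8,8a-octahydroazulen-4-yl 4-methoxybenzoate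
Conditions: Et3SiCl, Et3N, DMAP (cat.), CH2Cl2, 0 °C
Reagents that add atoms: chlorotriethylsilane, CC[Si](Cl)(CC)CC
Why: O-Silylation of the acidic enol hydroxyl (the hindered tertiary alcohol should not react with the silyl chloride) fixes C7 as an enol silane and leaves C8 as the only ketone.

Step 24
Reactants: 39 enol silane ketone
Product: 40 (3R,3aS,4S,8R,8aS)-3,8-dihydroxy-6,8a-dimethyl-3-(propan-2-yl)-7-[(triethylsilyl)oxy]-1,2,3,3a,4,5,8,8a-octahydroazulen-4-yl 4-methoxybenzoate
Conditions: NaBH4, CeCl3·7H2O, MeOH–THF, −78 °C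
Reagents that add atoms: none
Why: Luche 1,2-reduction, in which hydride should add to the C8 carbonyl on the face opposite the axial angular methyl on C8a (the course known for ketones next to an angular methyl, as in 17-keto steroids), placing the C8 hydroxyl cis to that methyl (8R), while the aryl ester is inert at this temperature.

Step 25
Reactants: 40 enol silane alcohol
Product: 41 (3R,3aS,4S,8R,8aS)-3,8-dihydroxy-6,8a-dimethyl-7-oxo-3-(propan-2-yl)-1,2,3,3a,4,7,8,8a-octahydroazulen-4-yl 4-methoxybenzoate
Conditions: Pd(OAc)2 (1.2 equiv), MeCN, rt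
Reagents that add atoms: none
Why: Saegusa oxidation, in which the enol silane is palladated at C6 and β-hydride elimination towards the ring C5–H should give the C5=C6 enone with the C7 ketone in place; no stereocentre is touched.

**Compound list**

1 | D-valine | CC(C)[C@@H](N)C(O)=O | starting material
2 | (R)-2-hydroxy-3-methylbutanoic acid | CC(C)[C@@H](O)C(O)=O | intermediate
3 | pivalaldehyde | CC(C)(C)C=O | starting material
4 | (2R,5R)-2-tert-butyl-5-(propan-2-yl)-1,3-dioxolan-4-one (cis) | CC(C)[C@H]1O[C@@H](C(C)(C)C)OC1=O | intermediate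
5 | allyl bromide | C=CCBr | starting material
6 | lithium enolate of 4 (not isolated) | [Li]OC1=C(C(C)C)O[C@@H](C(C)(C)C)O1 | intermediate
7 | (2R,5R)-2-tert-butyl-5-(prop-2-en-1-yl)-5-(propan-2-yl)-1,3-dioxolan-4-one (allyl trans to tert-butyl) | CC(C)[C@@]1(CC=C)O[C@@H](C(C)(C)C)OC1=O | intermediate
8 | (2R)-2-(propan-2-yl)pent-4-ene-1,2-diol | CC(C)[C@@](CO)(CC=C)O | intermediate
9 | (2R)-2-hydroxy-2-(propan-2-yl)pent-4-enal | CC(C)[C@@](C=O)(CC=C)O | intermediate
10 | (3R)-3-(propan-2-yl)hex-5-en-1-yn-3-ol | CC(C)[C@@](C#C)(CC=C)O | intermediate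
11 | dilithium alkoxide acetylide of 10 (not isolated) | CC(C)[C@@](C#C[Li])(CC=C)O[Li] | intermediate
12 | (3R)-3-(propan-2-yl)-1-(triethylsilyl)-3-[(triethylsilyl)oxy]hex-5-en-1-yne | CC(C)[C@@](C#C[Si](CC)(CC)CC)(CC=C)O[Si](CC)(CC)CC | intermediate
13 | B-alkyl-9-borabicyclo[3.3.1]nonane adduct of 12 (not isolated) | CC(C)[C@@](C#C[Si](CC)(CC)CC)(CCCB1C2CCCC1CCC2)O[Si](CC)(CC)CC | intermediate
14 | (4R)-4-(propan-2-yl)-6-(triethylsilyl)-4-[(triethylsilyl)oxy]hex-5-yn-1-ol | CC(C)[C@@](C#C[Si](CC)(CC)CC)(CCCO)O[Si](CC)(CC)CC | intermediate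
15 | (4R)-4-(propan-2-yl)-6-(triethylsilyl)-4-[(triethylsilyl)oxy]hex-5-ynal | CC(C)[C@@](C#C[Si](CC)(CC)CC)(CCC=O)O[Si](CC)(CC)CC | intermediate
16 | (3R)-3-(propan-2-yl)-1-(triethylsilyl)-3-[(triethylsilyl)oxy]hepta-1,6-diyne | CC(C)[C@@](C#C[Si](CC)(CC)CC)(CCC#C)O[Si](CC)(CC)CC | intermediate
17 | (E)-alkenyl dimethylalane from 16 (not isolated) | CC(C)[C@@](C#C[Si](CC)(CC)CC)(CC/C(C)=C/[Al](C)C)O[Si](CC)(CC)CC | intermediate
18 | (3R,6E)-7-iodo-6-methyl-3-(propan-2-yl)-1-(triethylsilyl)-3-[(triethylsilyl)oxy]hept-6-en-1-yne | CC(C)[C@@](C#C[Si](CC)(CC)CC)(CC/C(C)=C/I)O[Si](CC)(CC)CC | intermediate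
19 | (1-ethoxycyclopropoxy)trimethylsilane | CCOC1(CC1)O[Si](C)(C)C | starting material
20 | 1-ethoxycyclopropan-1-ol | CCOC1(O)CC1 | intermediate
21 | bromomagnesium 1-ethoxycyclopropan-1-olate (not isolated) | CCOC1(CC1)O[Mg]Br | intermediate
22 | cyclopropanone (not isolated) | O=C1CC1 | intermediate
23 | (E)-alkenyllithium from 18 (not isolated) | CC(C)[C@@](C#C[Si](CC)(CC)CC)(CC/C(C)=C/[Li])O[Si](CC)(CC)CC | intermediate
24 | 1-[(1E,5R)-2-methyl-5-(propan-2-yl)-7-(triethylsilyl)-5-[(triethylsilyl)oxy]hept-1-en-6-yn-1-yl]cyclopropan-1-ol | CC(C)[C@@](C#C[Si](CC)(CC)CC)(CC/C(C)=C/C1(O)CC1)O[Si](CC)(CC)CC | intermediate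
25 | tert-butyldimethylsilyl ether of 24 | CC(C)[C@@](C#C[Si](CC)(CC)CC)(CC/C(C)=C/C1(CC1)O[Si](C)(C)C(C)(C)C)O[Si](CC)(CC)CC | intermediate
26 | tert-butyl(dimethyl)({1-[(1E,5R)-2-methyl-5-(propan-2-yl)-5-[(triethylsilyl)oxy]hept-1-en-6-yn-1-yl]cyclopropyl}oxy)silane (key-step precursor) | C#C[C@](O[Si](CC)(CC)CC)(C(C)C)CC/C(C)=C/C1(O[Si](C)(C)C(C)(C)C)CC1 | intermediate
27 | (3R,8aR)-7-[(tert-butyldimethylsilyl)oxy]-8a-methyl-3-(propan-2-yl)-3-[(triethylsilyl)oxy]-1,2,3,5,6,8a-hexahydroazulene (methyl cis to the C3 silyloxy group) | C1=C2[C@](O[Si](CC)(CC)CC)(C(C)C)CC[C@]2(C)C=C(O[Si](C)(C)C(C)(C)C)CC1 | intermediate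
28 | C7–C8 silyloxy epoxide of 27 (not isolated; epoxide face unassigned) | C1=C2[C@](O[Si](CC)(CC)CC)(C(C)C)CC[C@]2(C)C3OC3(O[Si](C)(C)C(C)(C)C)CC1 | intermediate
29 | (3R,8aS)-8-[(tert-butyldimethylsilyl)oxy]-8a-methyl-3-(propan-2-yl)-3-[(triethylsilyl)oxy]-2,3,5,6,8,8a-hexahydroazulen-7(1H)-one (C8 unassigned) | C1=C2[C@](O[Si](CC)(CC)CC)(C(C)C)CC[C@]2(C)C(O[Si](C)(C)C(C)(C)C)C(=O)CC1 | intermediate
30 | C6–C7 lithium enolate of 29 (not isolated) | C1=C2[C@](O[Si](CC)(CC)CC)(C(C)C)CC[C@]2(C)C(O[Si](C)(C)C(C)(C)C)C(O[Li])=CC1 | intermediate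
31 | (3R,8aS)-8-[(tert-butyldimethylsilyl)oxy]-6,8a-dimethyl-3-(propan-2-yl)-3-[(triethylsilyl)oxy]-2,3,5,6,8,8a-hexahydroazulen-7(1H)-one (C6, C8 unassigned) | C1=C2[C@](O[Si](CC)(CC)CC)(C(C)C)CC[C@]2(C)C(O[Si](C)(C)C(C)(C)C)C(=O)C(C)C1 | intermediate
32 | C4 alkylborane / C7 borinate of 31 (not isolated) | B[C@H]2CC(C)C(OB)C(O[Si](C)(C)C(C)(C)C)[C@@]3(C)CC[C@@](O[Si](CC)(CC)CC)(C(C)C)[C@H]23 | intermediate
33 | (3R,3aS,4S,8aS)-8-[(tert-butyldimethylsilyl)oxy]-6,8a-dimethyl-3-(propan-2-yl)-3-[(triethylsilyl)oxy]decahydroazulene-4,7-diol (trans-fused; C4–OH and C3a–H on the face opposite the angular methyl; C6, C7, C8 unassigned) | O[C@H]2CC(C)C(O)C(O[Si](C)(C)C(C)(C)C)[C@@]3(C)CC[C@@](O[Si](CC)(CC)CC)(C(C)C)[C@H]23 | intermediate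
34 | 4-methoxybenzoyl chloride | COc1ccc(cc1)C(Cl)=O | starting material
35 | C4 4-methoxybenzoate of 33 | COc1ccc(cc1)C(=O)O[C@H]2CC(C)C(O)C(O[Si](C)(C)C(C)(C)C)[C@@]3(C)CC[C@@](O[Si](CC)(CC)CC)(C(C)C)[C@H]23 | intermediate
36 | (3R,3aS,4S,8aS)-3,7,8-trihydroxy-6,8a-dimethyl-3-(propan-2-yl)decahydroazulen-4-yl 4-methoxybenzoate (C6, C7, C8 unassigned) | COc1ccc(cc1)C(=O)O[C@H]2CC(C)C(O)C(O)[C@@]3(C)CC[C@@](O)(C(C)C)[C@H]23 | intermediate
37 | (3R,3aS,4S,8aS)-3-hydroxy-6,8a-dimethyl-7,8-dioxo-3-(propan-2-yl)decahydroazulen-4-yl 4-methoxybenzoate (not isolated; C6 unassigned) | COc1ccc(cc1)C(=O)O[C@H]2CC(C)C(=O)C(=O)[C@@]3(C)CC[C@@](O)(C(C)C)[C@H]23 | intermediate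
38 | (3R,3aS,4S,8aS)-3,7-dihydroxy-6,8a-dimethyl-8-oxo-3-(propan-2-yl)-1,2,3,3a,4,5,8,8a-octahydroazulen-4-yl 4-methoxybenzoate (diosphenol) | COc1ccc(cc1)C(=O)O[C@H]2CC(C)=C(O)C(=O)[C@@]3(C)CC[C@@](O)(C(C)C)[C@H]23 | intermediate
39 | (3R,3aS,4S,8aS)-3-hydroxy-6,8a-dimethyl-8-oxo-3-(propan-2-yl)-7-[(triethylsilyl)oxy]-1,2,3,3a,4,5,8,8a-octahydroazulen-4-yl 4-methoxybenzoate | COc1ccc(cc1)C(=O)O[C@H]2CC(C)=C(O[Si](CC)(CC)CC)C(=O)[C@@]3(C)CC[C@@](O)(C(C)C)[C@H]23 | intermediate
40 | (3R,3aS,4S,8R,8aS)-3,8-dihydroxy-6,8a-dimethyl-3-(propan-2-yl)-7-[(triethylsilyl)oxy]-1,2,3,3a,4,5,8,8a-octahydroazulen-4-yl 4-methoxybenzoate (C8–OH cis to the angular methyl) | COc1ccc(cc1)C(=O)O[C@H]2CC(C)=C(O[Si](CC)(CC)CC)[C@H](O)[C@@]3(C)CC[C@@](O)(C(C)C)[C@H]23 | intermediate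
41 | (3R,3aS,4S,8R,8aS)-3,8-dihydroxy-6,8a-dimethyl-7-oxo-3-(propan-2-yl)-1,2,3,3a,4,7,8,8a-octahydroazulen-4-yl 4-methoxybenzoate | COc1ccc(C(=O)O[C@H]2C=C(C)C(=O)[C@H](O)[C@@]3(C)CC[C@@](O)(C(C)C)[C@H]23)cc1 | target

**Totals**

Total step count: 25. Longest linear sequence: 24 steps (steps 1–11 and 13–25; step 12 is a one-step side branch).

**Steps most likely to fail**

1. Step 16 (cycloaddition). The alkyne may fail to insert at the fully substituted alkene terminus next to the quaternary propargylic carbon, so the enyne oligomerises or the vinylcyclopropane isomerises, or insertion may occur with poor facial selectivity at C8a. The fallback builds the six-membered homologue by a diene–yne [4+2] cycloaddition and expands it by one carbon. It sets out from 18: iodine–lithium exchange (tBuLi, through alkenyllithium 23) and acylation with N-methoxy-N-methylacetamide should give the silyl-alkynyl enone F1. K2CO3 in MeOH removes the alkynyl silyl group to give the terminal-alkyne enone F2. tBuMe2SiOTf/Et3N gives the 2-siloxydiene F3. Intramolecular [4+2] cycloaddition (Ni(cod)2 with tris(2-biphenylyl) phosphite in THF at rt, or heating in toluene), a reaction class that tolerates a diene terminus carrying two carbon substituents, should give the hydrindadiene F4. Rubottom oxidation as in step 17 gives the silyloxy ketone F5. Ring expansion with Me3SiCHN2 and Me3Al, in which the unhindered allylic CH2 should migrate in preference to the silyloxy-bearing neopentyl carbon, followed by protodesilylation on work-up, comes back to the route at 29.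

2. Step 19 (hydroboration). Borane may add only slowly to the alkene that lies between two quaternary carbons, or may add on the methyl-bearing face and give the cis-fused series. The fallback sets the two centres separately by a hydroxyl-directed epoxidation, a radical epoxide opening and an invertive esterification. It sets out from 31: buffered HF·pyridine at 0 °C should cleave only the triethylsilyl ether to give the allylic alcohol F6. VO(acac)2/tBuOOH epoxidises the alkene on the face of the C3 hydroxyl to give the epoxy ketone F7. Cp2TiCl (from Cp2TiCl2 and Zn) with 1,4-cyclohexadiene opens the epoxide homolytically at the more substituted C3a and leaves the ketone alone; hydrogen-atom transfer to the tertiary radical is expected on the face away from the angular methyl, the C3 oxygen and the C4 oxygen, giving the trans-fused C4 alcohol F8 with its hydroxyl on the methyl face. Mitsunobu esterification with 4-methoxybenzoic acid (PPh3, diisopropyl azodicarboxylate) inverts C4 and installs the ester to give the keto ester F9. HF·pyridine removes the remaining silyl ether to give the ketol F10, and Swern oxidation as in step 22 comes back to the route at 38.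

3. Step 25 (Saegusa oxidation). Palladation of the tetrasubstituted enol silane may be slow, β-hydride elimination may go to the exocyclic methylene, or the zerovalent palladium formed may ionise the allylic ester of the product. The fallback is a selenoxide elimination. It sets out from 40: PhSeCl in CH2Cl2 at −78 °C should convert the enol silane into the α-phenylselanyl ketone F11, and H2O2/pyridine at 0 °C gives the selenoxide, whose syn-elimination towards C5 comes back to the route at 41.

**Further compounds**

F1 | step 16 | (3E,7R)-4-methyl-7-(propan-2-yl)-9-(triethylsilyl)-7-[(triethylsilyl)oxy]non-3-en-8-yn-2-one | CC(C)[C@@](C#C[Si](CC)(CC)CC)(CC/C(C)=C/C(C)=O)O[Si](CC)(CC)CC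
F2 | step 16 | (3E,7R)-4-methyl-7-(propan-2-yl)-7-[(triethylsilyl)oxy]non-3-en-8-yn-2-one | CC(C)[C@@](C#C)(CC/C(C)=C/C(C)=O)O[Si](CC)(CC)CC
F3 | step 16 | 2-[(tert-butyldimethylsilyl)oxy]-1,3-diene from F2 | CC(C)[C@@](C#C)(CC/C(C)=C/C(=C)O[Si](C)(C)C(C)(C)C)O[Si](CC)(CC)CC
F4 | step 16 | bicyclo[4.3.0]nonadiene enol silane (six-membered-ring homologue of 27) | C1=C2[C@](O[Si](CC)(CC)CC)(C(C)C)CC[C@]2(C)C=C(O[Si](C)(C)C(C)(C)C)C1
F5 | step 16 | α-silyloxy cyclohexenone (six-membered-ring homologue of 29) | C1=C2[C@](O[Si](CC)(CC)CC)(C(C)C)CC[C@]2(C)C(O[Si](C)(C)C(C)(C)C)C(=O)C1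
F6 | step 19 | C3 alcohol from 31 (triethylsilyl group removed) | C1=C2[C@](O)(C(C)C)CC[C@]2(C)C(O[Si](C)(C)C(C)(C)C)C(=O)C(C)C1
F7 | step 19 | C3a–C4 epoxide of F6, oxygen cis to the C3 hydroxyl | O1[C@@H]2CC(C)C(=O)C(O[Si](C)(C)C(C)(C)C)[C@@]3(C)CC[C@@](O)(C(C)C)[C@@]123
F8 | step 19 | trans-fused C4 alcohol, hydroxyl cis to the angular methyl | O[C@@H]2CC(C)C(=O)C(O[Si](C)(C)C(C)(C)C)[C@@]3(C)CC[C@@](O)(C(C)C)[C@H]23
F9 | step 19 | C4 4-methoxybenzoate with inverted C4, C7 ketone, C8 silyl ether | COc1ccc(cc1)C(=O)O[C@H]2CC(C)C(=O)C(O[Si](C)(C)C(C)(C)C)[C@@]3(C)CC[C@@](O)(C(C)C)[C@H]23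
F10 | step 19 | C8 hydroxy C7 ketone from F9 | COc1ccc(cc1)C(=O)O[C@H]2CC(C)C(=O)C(O)[C@@]3(C)CC[C@@](O)(C(C)C)[C@H]23
F11 | step 25 | C6 phenylselanyl C7 ketone from 40 | COc1ccc(cc1)C(=O)O[C@H]2CC(C)([Se]c4ccccc4)C(=O)[C@H](O)[C@@]3(C)CC[C@@](O)(C(C)C)[C@H]23
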